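**Plan**

Locants: ring A is the 3,6-dihydroxy ring (C1–C6, chain C7–C15), ring B the acetylenic ring (primed locants). The retrosynthesis cuts C11=C12 and C11'=C12' (two Wittig reactions, C15 + C10 + C15), C6'–C7' (Sonogashira), C7=C8 (Horner–Wadsworth–Emmons) and, in ring A, C1–C6 together with C4=C5.
Ring A is an isophorone pattern: oxygen at C3, C4=C5 with the 5-methyl, gem-dimethyl C1 in a 1,3-relation to C3, and C6 carrying C7. With C3 as ketone and C7 as ester, C6 is a β-dicarbonyl carbon, so ring A is the Robinson-type annulation product of mesityl oxide (C1–C4) and ethyl acetoacetate (C5–C7).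
Forward: the annulation makes ring A first; ketalisation moves the alkene to C5=C6, epoxidation of the C7 allylic alcohol and later E1cB opening give the 6-hydroxy-4-en-3-one, and C7 is extended to the C15 dienal.
Ring B is taken ready-made from (4R,6R)-actinol (enol triflate, Sonogashira with a C6 enynol); its C15 phosphonium salt is joined to the C10 dialdehyde, and the C25 aldehyde is turned into a phosphonium salt and joined to the ring A dienal in the last step.
Stereochemistry: C6 from a Sharpless asymmetric epoxidation (the C6–O bond survives the epoxide opening), C3 from a Corey–Bakshi–Shibata reduction, C3' from the chiral pool ketone, E alkenes from the olefinations and the preformed (E)-enynol.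

Key step: step 1

Assumption: (4R,6R)-4-hydroxy-2,2,6-trimethylcyclohexanone (actinol), (2E,4E,6E)-2,7-dimethylocta-2,4,6-trienedial, (E)-3-methylpent-2-en-4-yn-1-ol and diethyl (3-cyano-2-methylallyl)phosphonate are taken as purchasable carotenoid and retinoid building blocks.

**Route**

Step 1
Reactants: 1 mesityl oxide (4-methylpent-3-en-2-one); 2 ethyl acetoacetate
Product: 5 (±)-ethyl 2,6,6-trimethyl-4-oxocyclohex-2-ene-1-carboxylate, via 1,5-diketone 3 (not isolated), via ketol 4 (not isolated)
Conditions: BF3·OEt2, neat, rt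
Reagents that add atoms: none
Why: BF3 activates enone 1 and enolises β-keto ester 2, whose doubly activated carbon (future C6) adds to the β,β-dimethyl terminus of 1 (future C1) to give 1,5-diketone 3; the methyl ketone of 3 then enolises toward its methyl group (future C4) and adds to the acetoacetate carbonyl (future C5) to give ketol 4, which dehydrates to enone 5, so that C1–C6, C4=C5 and the whole carbon skeleton of ring A arise in one operation. The closest known reaction type is the Robinson annulation of an enone with a β-keto ester in its Lewis acid variant, the same Michael/aldol-condensation sequence by which isophorone forms from mesityl oxide and acetone. Ring A closes in the aldol step in a 6-(enolendo)-exo-trig mode. The one stereocentre formed, C6, is not controlled and need not be, because the double-bond shift of step 2 erases it and step 4 sets it afresh. The step needs cross-annulation instead of self-condensation of 1, and the correct direction of aldol closure; the first should follow from the far higher enol content of the β-dicarbonyl carbon of 2, the second from the fact that only the methyl ketone of 3 can enolise toward a methyl group while the acetoacetate carbonyl, activated by the adjacent ester, is the better acceptor. The irreversible dehydration should pull the reversible, sterically costly Michael step forward.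

Step 2
Reactants: 5 (±)-ethyl 2,6,6-trimethyl-4-oxocyclohex-2-ene-1-carboxylate
Product: 6 ethyl 7,9,9-trimethyl-1,4-dioxaspiro[4.5]dec-7-ene-8-carboxylate
Conditions: ethylene glycol, p-TsOH (cat.), toluene, reflux, Dean–Stark trap
Reagents that add atoms: ethylene glycol, OCCO
Why: Acid-catalysed ketalisation passes through the dienol ether, and reprotonation at C4 should leave the alkene at C5=C6 in conjugation with the ester (the usual deconjugative ketalisation of enones), which removes the racemic C6 centre.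

Step 3
Reactants: 6 ethyl 7,9,9-trimethyl-1,4-dioxaspiro[4.5]dec-7-ene-8-carboxylate
Product: 7 (7,9,9-trimethyl-1,4-dioxaspiro[4.5]dec-7-en-8-yl)methanol
Conditions: iBu2AlH (2.5 equiv), CH2Cl2, −78 → 0 °C; aq. potassium sodium tartrate
Reagents that add atoms: none
Why: iBu2AlH should reduce the conjugated ester by 1,2-addition to the primary allylic alcohol (ester reduction) while the ketal is inert.

Step 4
Reactants: 7 (7,9,9-trimethyl-1,4-dioxaspiro[4.5]dec-7-en-8-yl)methanol
Product: 8 [(1S,6S)-4,4-(ethylenedioxy)-2,2,6-trimethyl-7-oxabicyclo[4.1.0]heptan-1-yl]methanol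
Conditions: Ti(OiPr)4, L-(+)-diethyl tartrate, tBuOOH, 4 Å molecular sieves, CH2Cl2, −20 °C
Reagents that add atoms: tert-butyl hydroperoxide, CC(C)(C)OO
Why: Sharpless asymmetric epoxidation, in which the allylic hydroxyl binds the Ti(OiPr)4/tartrate complex and the peroxide oxygen is delivered to one enantiotopic face of the tetrasubstituted C5=C6 bond, L-(+)-diethyl tartrate being selected by the face rule of this reaction so that C6 receives its oxygen in the arrangement that becomes 6R in the target.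

Step 5
Reactants: 8 [(1S,6S)-4,4-(ethylenedioxy)-2,2,6-trimethyl-7-oxabicyclo[4.1.0]heptan-1-yl]methanol
Product: 9 (1R,6S)-4,4-(ethylenedioxy)-2,2,6-trimethyl-7-oxabicyclo[4.1.0]heptane-1-carbaldehyde
Conditions: Dess–Martin periodinane, NaHCO3, CH2Cl2, 0 °C → rt
Reagents that add atoms: none
Why: Buffered Dess–Martin oxidation of the primary alcohol should spare the epoxide and the ketal, and no stereocentre is touched (the descriptor at C1 changes from S to R only through the new substituent priorities).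

Step 6
Reactants: 9 (1R,6S)-4,4-(ethylenedioxy)-2,2,6-trimethyl-7-oxabicyclo[4.1.0]heptane-1-carbaldehyde; 10 diethyl (3-cyano-2-methylallyl)phosphonate (E/Z mixture)
Product: 11 (2E,4E)-5-[(1R,6S)-4,4-(ethylenedioxy)-2,2,6-trimethyl-7-oxabicyclo[4.1.0]heptan-1-yl]-3-methylpenta-2,4-dienenitrile
Conditions: 10, NaH, THF, 0 °C; then 9, 0 °C → rt; chromatography
Reagents that add atoms: none
Why: Horner–Wadsworth–Emmons olefination, in which the delocalised phosphonate carbanion attacks the non-enolisable aldehyde through its phosphorus-bearing carbon and reversible addition followed by syn-elimination should give the E-configured C7=C8 bond, the trisubstituted C9=C10 bond being expected mainly E with the 9Z isomer removed by chromatography.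

Step 7
Reactants: 11 (2E,4E)-5-[(1R,6S)-4,4-(ethylenedioxy)-2,2,6-trimethyl-7-oxabicyclo[4.1.0]heptan-1-yl]-3-methylpenta-2,4-dienenitrile
Product: 13 (2E,4E)-5-[(1R)-1-hydroxy-2,6,6-trimethyl-4-oxocyclohex-2-en-1-yl]-3-methylpenta-2,4-dienenitrile, via epoxy ketone 12 (not isolated)
Conditions: 1 M HCl, acetone, rt; then DBU (cat.), CH2Cl2, 0 °C
Reagents that add atoms: water, O
Why: Ketal hydrolysis unmasks the C3 ketone, and the resulting β,γ-epoxy ketone 12 should open by an E1cB process (enolisation toward C4, cleavage of the C5–O bond) to the γ-hydroxy enone, the C6–O bond and therefore the C6 configuration being retained.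

Step 8
Reactants: 13 (2E,4E)-5-[(1R)-1-hydroxy-2,6,6-trimethyl-4-oxocyclohex-2-en-1-yl]-3-methylpenta-2,4-dienenitrile
Product: 14 (2E,4E)-5-[(1R,4S)-1,4-dihydroxy-2,6,6-trimethylcyclohex-2-en-1-yl]-3-methylpenta-2,4-dienenitrile
Conditions: (R)-2-methyl-CBS-oxazaborolidine (0.5 equiv), catecholborane (3 equiv), toluene, −78 → −40 °C; MeOH, then aq. NaHCO3
Reagents that add atoms: none
Why: Corey–Bakshi–Shibata reduction, in which the (R)-oxazaborolidine treats the alkenyl flank (C4) as the large and the C2 methylene as the small group and should deliver hydride to give the 3S carbinol; in the preferred half-chair with pseudoaxial side chain this is the face anti to the syn-axial C1 methyl, so reagent and substrate bias should agree and place the 3-OH cis to the 6-OH, while catecholborane at low temperature spares the dienenitrile.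

Step 9
Reactants: 14 (2E,4E)-5-[(1R,4S)-1,4-dihydroxy-2,6,6-trimethylcyclohex-2-en-1-yl]-3-methylpenta-2,4-dienenitrile
Product: 15 (2E,4E)-5-[(1R,4S)-1,4-dihydroxy-2,6,6-trimethylcyclohex-2-en-1-yl]-3-methylpenta-2,4-dienal
Conditions: iBu2AlH (4 equiv), CH2Cl2, −78 °C; wet SiO2, 0 °C
Reagents that add atoms: water, O
Why: iBu2AlH should add once to the nitrile to give the N-aluminated aldimine, hydrolysed on wet silica gel to the dienal (nitrile half-reduction), the two hydroxyls being carried as O–Al species and regenerated on work-up without any change at C3 or C6.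

Step 10
Reactants: 16 (4R,6R)-4-hydroxy-2,2,6-trimethylcyclohexan-1-one (actinol)
Product: 17 (4R,6R)-2,2,6-trimethyl-4-[(triethylsilyl)oxy]cyclohexan-1-one
Conditions: Et3SiCl, imidazole, DMF, 0 °C → rt
Reagents that add atoms: chlorotriethylsilane, CC[Si](Cl)(CC)CC
Why: Standard silylation of the secondary alcohol, which protects the C3' oxygen for the enolate chemistry without touching its configuration.

Step 11
Reactants: 17 (4R,6R)-2,2,6-trimethyl-4-[(triethylsilyl)oxy]cyclohexan-1-one
Product: 18 (4R)-2,6,6-trimethyl-4-[(triethylsilyl)oxy]cyclohex-1-en-1-yl trifluoromethanesulfonate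
Conditions: LiN(iPr)2, THF, −78 → 0 °C; PhNTf2, −78 °C → rt
Reagents that add atoms: N-phenylbis(trifluoromethanesulfonimide), O=S(=O)(N(c1ccccc1)S(=O)(=O)C(F)(F)F)C(F)(F)F
Why: The ketone can enolise only toward C6, so the single tetrasubstituted enolate should form and be O-triflated by PhNTf2 (enol triflate formation), the C6 centre being lost by design and the silyloxy-bearing centre untouched.

Step 12
Reactants: 18 (4R)-2,6,6-trimethyl-4-[(triethylsilyl)oxy]cyclohex-1-en-1-yl trifluoromethanesulfonate; 19 (E)-3-methylpent-2-en-4-yn-1-ol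
Product: 20 (2E)-3-methyl-5-{(4R)-2,6,6-trimethyl-4-[(triethylsilyl)oxy]cyclohex-1-en-1-yl}pent-2-en-4-yn-1-ol
Conditions: Pd(PPh3)4 (cat.), CuI (cat.), iPr2NH, DMF, rt
Reagents that add atoms: none
Why: Sonogashira coupling, in which oxidative addition of zerovalent palladium into the vinyl triflate, transfer of the alkynyl group from the acetylide generated with CuI and reductive elimination should form the C6'–C7' bond with the preset E geometry of the enyne unchanged.

Step 13
Reactants: 20 (2E)-3-methyl-5-{(4R)-2,6,6-trimethyl-4-[(triethylsilyl)oxy]cyclohex-1-en-1-yl}pent-2-en-4-yn-1-ol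
Product: 23 tributyl[(2E)-3-methyl-5-{(4R)-2,6,6-trimethyl-4-[(triethylsilyl)oxy]cyclohex-1-en-1-yl}pent-2-en-4-yn-1-yl]phosphonium bromide, via allylic mesylate 21 (not isolated), via allylic bromide 22 (not isolated)
Conditions: MsCl, Et3N, THF, −30 °C; LiBr, 0 °C; then Bu3P, 0 °C → rt
Reagents that add atoms: lithium bromide, [Li+].[Br-]; tributylphosphine, CCCCP(CCCC)CCCC
Why: Mesylation and SN2 displacement by bromide give the primary allylic bromide under non-acidic conditions that spare the silyl ether, and SN2 alkylation of Bu3P gives the salt, a trialkylphosphonium group being chosen because its allylic ylide is less delocalised and more reactive than a triarylphosphonium ylide, which should keep the 9'E geometry and favour an E alkene in step 14.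

Step 14
Reactants: 23 tributyl[(2E)-3-methyl-5-{(4R)-2,6,6-trimethyl-4-[(triethylsilyl)oxy]cyclohex-1-en-1-yl}pent-2-en-4-yn-1-yl]phosphonium bromide; 24 (2E,4E,6E)-2,7-dimethylocta-2,4,6-trienedial
Product: 25 (2E,4E,6E,8E,10E)-2,7,11-trimethyl-13-{(4R)-2,6,6-trimethyl-4-[(triethylsilyl)oxy]cyclohex-1-en-1-yl}trideca-2,4,6,8,10-pentaen-12-ynal
Conditions: 23, KOtBu, THF, −78 °C; ylide added to 24 (2 equiv), −78 → 0 °C, dark
Reagents that add atoms: none
Why: Wittig reaction, in which the allylic tributylphosphonium ylide should condense with one formyl group of the dialdehyde (used in excess, inverse addition) to give the E-configured C11'=C12' bond, the remaining formyl group of the longer polyenal being less electrophilic and so slower to react a second time.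

Step 15
Reactants: 25 (2E,4E,6E,8E,10E)-2,7,11-trimethyl-13-{(4R)-2,6,6-trimethyl-4-[(triethylsilyl)oxy]cyclohex-1-en-1-yl}trideca-2,4,6,8,10-pentaen-12-ynal
Product: 26 (2E,4E,6E,8E,10E)-2,7,11-trimethyl-13-{(4R)-2,6,6-trimethyl-4-[(triethylsilyl)oxy]cyclohex-1-en-1-yl}trideca-2,4,6,8,10-pentaen-12-yn-1-ol
Conditions: NaBH4, MeOH/CH2Cl2, 0 °C, dark
Reagents that add atoms: none
Why: NaBH4 should reduce the polyenal by 1,2-addition to the primary polyenylic alcohol (carbonyl reduction) without touching the alkenes, the alkyne or the silyl ether.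

Step 16
Reactants: 26 (2E,4E,6E,8E,10E)-2,7,11-trimethyl-13-{(4R)-2,6,6-trimethyl-4-[(triethylsilyl)oxy]cyclohex-1-en-1-yl}trideca-2,4,6,8,10-pentaen-12-yn-1-ol
Product: 27 [(2E,4E,6E,8E,10E)-13-[(4R)-4-hydroxy-2,6,6-trimethylcyclohex-1-en-1-yl]-2,7,11-trimethyltrideca-2,4,6,8,10-pentaen-12-yn-1-yl]triphenylphosphonium bromide
Conditions: PPh3·HBr (1.3 equiv), MeOH/CH2Cl2, rt, dark
Reagents that add atoms: triphenylphosphine hydrobromide, Br.c1ccc(cc1)P(c1ccccc1)c1ccccc1
Why: PPh3·HBr ionises the polyenylic alcohol to a delocalised cation that PPh3 should capture at the primary terminus (allylic phosphonium salt formation), and the acidic methanol should cleave the triethylsilyl ether in the same operation, so that no protecting group is left for the end of the route.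

Step 17
Reactants: 27 [(2E,4E,6E,8E,10E)-13-[(4R)-4-hydroxy-2,6,6-trimethylcyclohex-1-en-1-yl]-2,7,11-trimethyltrideca-2,4,6,8,10-pentaen-12-yn-1-yl]triphenylphosphonium bromide; 15 (2E,4E)-5-[(1R,4S)-1,4-dihydroxy-2,6,6-trimethylcyclohex-2-en-1-yl]-3-methylpenta-2,4-dienal
Product: 28 (3R,3'S,6'R)-7,8-didehydro-β,ε-carotene-3,3',6'-triol, all-E (target; 3S,6R,3'R in the locants used here)
Conditions: NaOMe, MeOH/CH2Cl2, 0 °C → rt, dark, Ar; preparative HPLC
Reagents that add atoms: none
Why: Wittig reaction under conditions that tolerate free hydroxyls, in which the polyenyl ylide and the dienal should form the C11=C12 bond mainly as the E isomer (a hindered 11Z isomer is expected to revert on standing in solution under conditions too mild to equilibrate the 9' alkene next to the alkyne), all three stereocentres being already in place and untouched.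

**Compound list**

1 | mesityl oxide (4-methylpent-3-en-2-one) | CC(C)=CC(C)=O | starting material
2 | ethyl acetoacetate | CCOC(=O)CC(C)=O | starting material
3 | ethyl 2-acetyl-3,3-dimethyl-5-oxohexanoate (racemic) | CCOC(=O)C(C(C)=O)C(C)(C)CC(C)=O | intermediate
4 | ethyl 2-hydroxy-2,6,6-trimethyl-4-oxocyclohexane-1-carboxylate (stereoisomer mixture) | CCOC(=O)C1C(C)(O)CC(=O)CC1(C)C | intermediate
5 | (±)-ethyl 2,6,6-trimethyl-4-oxocyclohex-2-ene-1-carboxylate | CCOC(=O)C1C(C)=CC(=O)CC1(C)C | intermediate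
6 | ethyl 7,9,9-trimethyl-1,4-dioxaspiro[4.5]dec-7-ene-8-carboxylate | CCOC(=O)C1=C(C)CC2(OCCO2)CC1(C)C | intermediate
7 | (7,9,9-trimethyl-1,4-dioxaspiro[4.5]dec-7-en-8-yl)methanol | OCC1=C(C)CC2(OCCO2)CC1(C)C | intermediate
8 | [(1S,6S)-4,4-(ethylenedioxy)-2,2,6-trimethyl-7-oxabicyclo[4.1.0]heptan-1-yl]methanol | C[C@]12CC3(OCCO3)CC(C)(C)[C@]1(O2)CO | intermediate
9 | (1R,6S)-4,4-(ethylenedioxy)-2,2,6-trimethyl-7-oxabicyclo[4.1.0]heptane-1-carbaldehyde | C[C@]12CC3(OCCO3)CC(C)(C)[C@]1(O2)C=O | intermediate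
10 | diethyl (3-cyano-2-methylallyl)phosphonate (E/Z mixture) | CCOP(=O)(OCC)CC(C)=CC#N | starting material
11 | (2E,4E)-5-[(1R,6S)-4,4-(ethylenedioxy)-2,2,6-trimethyl-7-oxabicyclo[4.1.0]heptan-1-yl]-3-methylpenta-2,4-dienenitrile | C[C@]12CC3(OCCO3)CC(C)(C)[C@]1(O2)/C=C/C(C)=C/C#N | intermediate
12 | (2E,4E)-3-methyl-5-[(1R,6S)-2,2,6-trimethyl-4-oxo-7-oxabicyclo[4.1.0]heptan-1-yl]penta-2,4-dienenitrile | C[C@]12CC(=O)CC(C)(C)[C@]1(O2)/C=C/C(C)=C/C#N | intermediate
13 | (2E,4E)-5-[(1R)-1-hydroxy-2,6,6-trimethyl-4-oxocyclohex-2-en-1-yl]-3-methylpenta-2,4-dienenitrile | CC1=CC(=O)CC(C)(C)[C@]1(O)/C=C/C(C)=C/C#N | intermediate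
14 | (2E,4E)-5-[(1R,4S)-1,4-dihydroxy-2,6,6-trimethylcyclohex-2-en-1-yl]-3-methylpenta-2,4-dienenitrile | CC1=C[C@@H](O)CC(C)(C)[C@]1(O)/C=C/C(C)=C/C#N | intermediate
15 | (2E,4E)-5-[(1R,4S)-1,4-dihydroxy-2,6,6-trimethylcyclohex-2-en-1-yl]-3-methylpenta-2,4-dienal | CC1=C[C@@H](O)CC(C)(C)[C@]1(O)/C=C/C(C)=C/C=O | intermediate
16 | (4R,6R)-4-hydroxy-2,2,6-trimethylcyclohexan-1-one (actinol) | C[C@@H]1C[C@@H](O)CC(C)(C)C1=O | starting material
17 | (4R,6R)-2,2,6-trimethyl-4-[(triethylsilyl)oxy]cyclohexan-1-one | C[C@@H]1C[C@@H](O[Si](CC)(CC)CC)CC(C)(C)C1=O | intermediate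
18 | (4R)-2,6,6-trimethyl-4-[(triethylsilyl)oxy]cyclohex-1-en-1-yl trifluoromethanesulfonate | FC(F)(F)S(=O)(=O)OC1=C(C)C[C@@H](O[Si](CC)(CC)CC)CC1(C)C | intermediate
19 | (E)-3-methylpent-2-en-4-yn-1-ol | C#C/C(C)=C/CO | starting material
20 | (2E)-3-methyl-5-{(4R)-2,6,6-trimethyl-4-[(triethylsilyl)oxy]cyclohex-1-en-1-yl}pent-2-en-4-yn-1-ol | OC/C=C(\C)C#CC1=C(C)C[C@@H](O[Si](CC)(CC)CC)CC1(C)C | intermediate
21 | (2E)-3-methyl-5-{(4R)-2,6,6-trimethyl-4-[(triethylsilyl)oxy]cyclohex-1-en-1-yl}pent-2-en-4-yn-1-yl methanesulfonate | CS(=O)(=O)OC/C=C(\C)C#CC1=C(C)C[C@@H](O[Si](CC)(CC)CC)CC1(C)C | intermediate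
22 | {[(1R)-4-[(3E)-5-bromo-3-methylpent-3-en-1-yn-1-yl]-3,5,5-trimethylcyclohex-3-en-1-yl]oxy}triethylsilane | BrC/C=C(\C)C#CC1=C(C)C[C@@H](O[Si](CC)(CC)CC)CC1(C)C | intermediate
23 | tributyl[(2E)-3-methyl-5-{(4R)-2,6,6-trimethyl-4-[(triethylsilyl)oxy]cyclohex-1-en-1-yl}pent-2-en-4-yn-1-yl]phosphonium bromide | CCCC[P+](CCCC)(CCCC)C/C=C(\C)C#CC1=C(C)C[C@@H](O[Si](CC)(CC)CC)CC1(C)C.[Br-] | intermediate
24 | (2E,4E,6E)-2,7-dimethylocta-2,4,6-trienedial | O=C/C(C)=C/C=C/C=C(\C)C=O | starting material
25 | (2E,4E,6E,8E,10E)-2,7,11-trimethyl-13-{(4R)-2,6,6-trimethyl-4-[(triethylsilyl)oxy]cyclohex-1-en-1-yl}trideca-2,4,6,8,10-pentaen-12-ynal | O=C/C(C)=C/C=C/C=C(C)/C=C/C=C(\C)C#CC1=C(C)C[C@@H](O[Si](CC)(CC)CC)CC1(C)C | intermediate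
26 | (2E,4E,6E,8E,10E)-2,7,11-trimethyl-13-{(4R)-2,6,6-trimethyl-4-[(triethylsilyl)oxy]cyclohex-1-en-1-yl}trideca-2,4,6,8,10-pentaen-12-yn-1-ol | OC/C(C)=C/C=C/C=C(C)/C=C/C=C(\C)C#CC1=C(C)C[C@@H](O[Si](CC)(CC)CC)CC1(C)C | intermediate
27 | [(2E,4E,6E,8E,10E)-13-[(4R)-4-hydroxy-2,6,6-trimethylcyclohex-1-en-1-yl]-2,7,11-trimethyltrideca-2,4,6,8,10-pentaen-12-yn-1-yl]triphenylphosphonium bromide | c1ccccc1[P+](c1ccccc1)(c1ccccc1)C/C(C)=C/C=C/C=C(C)/C=C/C=C(\C)C#CC1=C(C)C[C@@H](O)CC1(C)C.[Br-] | intermediate
28 | (3R,3'S,6'R)-7,8-didehydro-β,ε-carotene-3,3',6'-triol, all-E (3S,6R,3'R in the locants used here) | CC1=C[C@@H](O)CC(C)(C)[C@]1(O)/C=C/C(C)=C/C=C/C(C)=C/C=C/C=C(C)/C=C/C=C(\C)C#CC1=C(C)C[C@@H](O)CC1(C)C | target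

**Summary**

Total step count: 17. Longest linear sequence: 10 steps (steps 1–9, then 17); the ring B branch (steps 10–16, then 17) has 8.

Steps most likely to fail, with fallbacks:

Step 8 (insufficient facial selectivity, or slow reduction because the free tertiary hydroxyl binds the borane). Setting out from 13, a Luche reduction (NaBH4, CeCl3·7H2O, MeOH, −40 °C) is used without a chiral reagent. Whatever cis-diol 14 forms is separated and kept. The epimeric trans-diol (2E,4E)-5-[(1R,4R)-1,4-dihydroxy-2,6,6-trimethylcyclohex-2-en-1-yl]-3-methylpenta-2,4-dienenitrile F1 is inverted at the secondary allylic carbinol by a Mitsunobu reaction (PPh3, diisopropyl azodicarboxylate, 4-nitrobenzoic acid, THF, 0 °C) to (1S,4R)-4-[(1E,3E)-4-cyano-3-methylbuta-1,3-dien-1-yl]-4-hydroxy-3,5,5-trimethylcyclohex-2-en-1-yl 4-nitrobenzoate F2. Methanolysis of F2 (K2CO3, MeOH, 0 °C) returns to the route at 14, so both epimers are funnelled into the cis-diol.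

Step 14 (erosion of the 9'E geometry in the enyne-conjugated ylide, or condensation at both formyl groups). The polarity of the union is reversed so that no ylide is conjugated with the enyne. Setting out from 20, MnO2 in CH2Cl2 should give (2E)-3-methyl-5-{(4R)-2,6,6-trimethyl-4-[(triethylsilyl)oxy]cyclohex-1-en-1-yl}pent-2-en-4-ynal F3. Dialdehyde 24 is reduced (NaBH4, MeOH, 0 °C) to (2E,4E,6E)-2,7-dimethylocta-2,4,6-triene-1,8-diol F4. One equivalent of PPh3·HBr in MeOH converts F4 into [(2E,4E,6E)-8-hydroxy-2,7-dimethylocta-2,4,6-trien-1-yl]triphenylphosphonium bromide F5, unchanged diol being recycled. Wittig reaction of F5 with F3 (NaOMe, MeOH/CH2Cl2) should give the C25 allylic alcohol directly and returns to the route at 26, bypassing steps 13 to 15.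

Step 4 (slow or poorly enantioselective oxygen transfer to the hindered tetrasubstituted alkene). Setting out from 7, epoxidation with mCPBA (NaHCO3, CH2Cl2, 0 °C) gives racemic [4,4-(ethylenedioxy)-2,2,6-trimethyl-7-oxabicyclo[4.1.0]heptan-1-yl]methanol F6. F6 is acylated with (1S)-camphanic chloride (pyridine, DMAP, CH2Cl2), and the diastereomeric esters are separated by crystallisation or chromatography. The ester of the wanted epoxide, [(1S,6S)-4,4-(ethylenedioxy)-2,2,6-trimethyl-7-oxabicyclo[4.1.0]heptan-1-yl]methyl (1S,4R)-4,7,7-trimethyl-3-oxo-2-oxabicyclo[2.2.1]heptane-1-carboxylate F7, is cleaved with K2CO3 in MeOH to return to the route at 8.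

Further compounds
F1 | step 8 | (2E,4E)-5-[(1R,4R)-1,4-dihydroxy-2,6,6-trimethylcyclohex-2-en-1-yl]-3-methylpenta-2,4-dienenitrile | CC1=C[C@H](O)CC(C)(C)[C@]1(O)/C=C/C(C)=C/C#N
F2 | step 8 | (1S,4R)-4-[(1E,3E)-4-cyano-3-methylbuta-1,3-dien-1-yl]-4-hydroxy-3,5,5-trimethylcyclohex-2-en-1-yl 4-nitrobenzoate | CC1=C[C@@H](OC(=O)c2ccc(cc2)[N+](=O)[O-])CC(C)(C)[C@]1(O)/C=C/C(C)=C/C#N
F3 | step 14 | (2E)-3-methyl-5-{(4R)-2,6,6-trimethyl-4-[(triethylsilyl)oxy]cyclohex-1-en-1-yl}pent-2-en-4-ynal | O=C/C=C(\C)C#CC1=C(C)C[C@@H](O[Si](CC)(CC)CC)CC1(C)C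
F4 | step 14 | (2E,4E,6E)-2,7-dimethylocta-2,4,6-triene-1,8-diol | OC/C(C)=C/C=C/C=C(\C)CO
F5 | step 14 | [(2E,4E,6E)-8-hydroxy-2,7-dimethylocta-2,4,6-trien-1-yl]triphenylphosphonium bromide | OC/C(C)=C/C=C/C=C(\C)C[P+](c1ccccc1)(c1ccccc1)c1ccccc1.[Br-]
F6 | step 4 | racemic [4,4-(ethylenedioxy)-2,2,6-trimethyl-7-oxabicyclo[4.1.0]heptan-1-yl]methanol | CC12CC3(OCCO3)CC(C)(C)C1(O2)CO
F7 | step 4 | [(1S,6S)-4,4-(ethylenedioxy)-2,2,6-trimethyl-7-oxabicyclo[4.1.0]heptan-1-yl]methyl (1S,4R)-4,7,7-trimethyl-3-oxo-2-oxabicyclo[2.2.1]heptane-1-carboxylate | C[C@]12CC3(OCCO3)CC(C)(C)[C@]1(O2)COC(=O)[C@@]45CC[C@@](C)(C(=O)O4)C5(C)C
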